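## Retrosynthetic overview

1. Feature: ring A carries oxygen on four neighbouring carbons (C5, C6, C7, C8), which is the oxygen pattern of a squaric diester. The other two ring A carbons, C4a and C8a, are the C5=C6 enol ether double bond of a 2-aryl-4H-pyran-4-one (ring C with ring B attached).
2. Target 15 ⇐ 14 by cleaving the C6 methyl ether beside the chelated C5 hydroxyl; 14 ⇐ 13 by removing the benzyl group from O2'.
3. 13 ⇐ 10 at the C4a–C5 bond: ring A is closed last, by cyclobutenone ring opening and six-electron electrocyclisation.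
4. 10 ⇐ pyranone 6 + dimethyl squarate 7 at the C8–C8a bond: the pyranone, magnesiated beside its ring oxygen, adds to a squarate carbonyl, and the carbinol is O-methylated.
5. 6 ⇐ 1 (ring B, purchased): benzylation, Claisen condensation, terminal formylation and cyclodehydration build ring C. Ring order: B → C → A.

Key step: step 6

Assumption: in pyranone 6 the aryl group sits at C2, so the carbon that is metalated is C6 (beside the ring oxygen, later C8a) and the carbon that closes ring A is C5 (later C4a). TMPMgCl·LiCl (TMP = 2,2,6,6-tetramethylpiperidide) is taken to remove the C6 proton, as such bases do at C2 of chromones.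

## Route

Step 1
Reactants: 1 2'-hydroxy-6'-methoxyacetophenone; 2 benzyl bromide
Product: 3 1-[2-(benzyloxy)-6-methoxyphenyl]ethan-1-one
Conditions: K2CO3, DMF, 60 °C
Reagents that add atoms: none
Why: Williamson ether synthesis, in which K2CO3 in DMF frees the phenoxide from its hydrogen bond to the ketone and the benzylic bromide alkylates it, giving an ether that withstands the later bases and the thermolysis and is removed by hydrogenolysis.

Step 2
Reactants: 3 1-[2-(benzyloxy)-6-methoxyphenyl]ethan-1-one
Product: 4 1-[2-(benzyloxy)-6-methoxyphenyl]butane-1,3-dione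
Conditions: NaH (2.5 equiv), EtOAc (excess), THF, 0 °C → reflux; aq. HCl
Reagents that add atoms: ethyl acetate, CCOC(C)=O
Why: crossed Claisen condensation, in which the methyl ketone enolate acylates on the unhindered methyl carbon and the equilibrium is drawn to the stabilised sodium diketonate.

Step 3
Reactants: 4 1-[2-(benzyloxy)-6-methoxyphenyl]butane-1,3-dione
Product: 6 2-[2-(benzyloxy)-6-methoxyphenyl]-4H-pyran-4-one, via formyl diketone 5 (not isolated)
Conditions: LDA (3.2 equiv), THF, −78 → 0 °C; HCO2Et, −78 → 0 °C; aq. HCl; then TsOH·H2O (cat.), PhMe, 60 °C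
Reagents that add atoms: ethyl formate, CCOC=O
Why: terminal acylation of a 1,3-diketone dianion (the aryl side has no α-hydrogen, so the second deprotonation can only occur at the methyl group) followed by acid-catalysed cyclodehydration of the 1,3,5-tricarbonyl compound to the 4-pyranone, under acid mild enough to keep the benzyl ether.

Step 4
Reactants: 6 2-[2-(benzyloxy)-6-methoxyphenyl]-4H-pyran-4-one; 7 dimethyl squarate
Product: 9 racemic 4-{6-[2-(benzyloxy)-6-methoxyphenyl]-4-oxo-4H-pyran-2-yl}-4-hydroxy-2,3-dimethoxycyclobut-2-en-1-one, via pyranonylmagnesium chloride 8 (not isolated)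
Conditions: TMPMgCl·LiCl (1.2 equiv), THF, −40 °C; then 7 (1.5 equiv), −40 → −20 °C; sat. aq. NH4Cl
Reagents that add atoms: none
Why: deprotonative magnesiation with a hindered magnesium amide at the most acidic ring C–H (C6, beside the ring oxygen and β to the carbonyl, as at C2 of chromones) followed by 1,2-addition of the organomagnesium to one squarate carbonyl, which stops after one addition because the alkoxide adduct is a far weaker electrophile; the carbinol carbon forms as a racemate and becomes sp2 in step 6.

Step 5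
Reactants: 9 racemic 4-{6-[2-(benzyloxy)-6-methoxyphenyl]-4-oxo-4H-pyran-2-yl}-4-hydroxy-2,3-dimethoxycyclobut-2-en-1-one
Product: 10 racemic 4-{6-[2-(benzyloxy)-6-methoxyphenyl]-4-oxo-4H-pyran-2-yl}-2,3,4-trimethoxycyclobut-2-en-1-one
Conditions: MeI (excess), Ag2O, MeCN, rt, dark
Reagents that add atoms: iodomethane, CI
Why: Purdie methylation of the tertiary carbinol under conditions without strong base, which should neither open the hydroxycyclobutenone nor alkylate the pyranone carbonyl oxygen, and which installs the later C8 methoxy group.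

Step 6
Reactants: 10 racemic 4-{6-[2-(benzyloxy)-6-methoxyphenyl]-4-oxo-4H-pyran-2-yl}-2,3,4-trimethoxycyclobut-2-en-1-one
Product: 13 2'-(benzyloxy)-5-hydroxy-6,7,8,6'-tetramethoxyflavone, via vinylketene 11 (not isolated), via cyclohexadienone 12 (not isolated)
Conditions: PhMe (0.01 M, degassed), 110 °C, Ar
Reagents that add atoms: none
Why: Proposed new method: heating should open 10 by conrotatory four-electron electrocyclic cleavage of the C1–C4 bond of the cyclobutenone, the 4-methoxy group turning outward, to vinylketene 11 with the pyranonyl group cis to the ketene; disrotatory six-electron electrocyclisation through the C5=C6 bond of the pyranone then joins the ketene carbon to pyranone C5 (the C4a–C5 bond of the flavone) and closes ring A as the six-membered dienone 12, which enolises to phenol 13. The closest known reaction is the Moore rearrangement of squarate-derived 4-aryl-, 4-heteroaryl- and 4-alkenyl-4-alkoxycyclobutenones to annulated hydroquinone monoethers, in which a free 4-pyranone has not served as the two-electron component. The ketene carbon becomes C5 with its free hydroxyl, the two squarate ether carbons become C6 and C7 and the methylated carbinol carbon becomes C8, so the oxygen pattern follows from the skeleton; the carbinol stereocentre of 10 becomes sp2 and the sp3 centre C4a of 12 is lost on enolisation, so no stereocentre has to be controlled. The step needs the pyranone and not the methoxy group to turn inward, which the outward preference of a donor substituent at C4 secures, and it needs closure to outrun ketene dimerisation, which high dilution and the enol ether character of pyranone C5 (β to the ring oxygen, hence nucleophilic toward the ketene carbon) should secure. The hydrogen bond of the new C5 hydroxyl to the C4 carbonyl and the gain of a benzene ring should make the closure irreversible.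

Step 7
Reactants: 13 2'-(benzyloxy)-5-hydroxy-6,7,8,6'-tetramethoxyflavone
Product: 14 5,2'-dihydroxy-6,7,8,6'-tetramethoxyflavone
Conditions: H2 (1 atm), 10% Pd/C, EtOAc, rt
Reagents that add atoms: none
Why: catalytic hydrogenolysis of a benzyl aryl ether, which should be much faster than reduction of the C2=C3 bond of the flavone (a vinylogous ester conjugated with both rings) when the reaction is stopped after one equivalent of H2.

Step 8
Reactants: 14 5,2'-dihydroxy-6,7,8,6'-tetramethoxyflavone
Product: 15 5,6,2'-trihydroxy-7,8,6'-trimethoxyflavone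
Conditions: AlBr3 (8 equiv), MeCN, 0 °C → rt; then 2 M HCl, 50 °C
Reagents that add atoms: none
Why: Lewis acid cleavage of an aryl methyl ether directed by a neighbouring chelated hydroxyl, in which the aluminium phenoxide held between O5 and the C4 carbonyl binds the oxygen of the C6 methoxy group and bromide removes that methyl group by SN2, while the C7 and C8 ethers have no aluminium phenoxide beside them and the C6' ether is an ordinary anisole that should survive AlBr3 in acetonitrile at this temperature.

## Compound list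

1 | 2'-hydroxy-6'-methoxyacetophenone | COc1cccc(O)c1C(C)=O | starting material
2 | benzyl bromide | BrCc1ccccc1 | starting material
3 | 1-[2-(benzyloxy)-6-methoxyphenyl]ethan-1-one | COc1cccc(OCc2ccccc2)c1C(C)=O | intermediate
4 | 1-[2-(benzyloxy)-6-methoxyphenyl]butane-1,3-dione | COc1cccc(OCc2ccccc2)c1C(=O)CC(C)=O | intermediate
5 | 5-[2-(benzyloxy)-6-methoxyphenyl]-3,5-dioxopentanal (drawn as the keto form) | COc1cccc(OCc2ccccc2)c1C(=O)CC(=O)CC=O | intermediate
6 | 2-[2-(benzyloxy)-6-methoxyphenyl]-4H-pyran-4-one | COc1cccc(OCc2ccccc2)c1-c1cc(=O)cco1 | intermediate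
7 | dimethyl squarate (3,4-dimethoxycyclobut-3-ene-1,2-dione) | COC1=C(OC)C(=O)C1=O | starting material
8 | {6-[2-(benzyloxy)-6-methoxyphenyl]-4-oxo-4H-pyran-2-yl}magnesium chloride (LiCl complex) | COc1cccc(OCc2ccccc2)c1-c1cc(=O)cc([Mg]Cl)o1 | intermediate
9 | racemic 4-{6-[2-(benzyloxy)-6-methoxyphenyl]-4-oxo-4H-pyran-2-yl}-4-hydroxy-2,3-dimethoxycyclobut-2-en-1-one | COC1=C(OC)C(O)(c2cc(=O)cc(-c3c(OC)cccc3OCc3ccccc3)o2)C1=O | intermediate
10 | racemic 4-{6-[2-(benzyloxy)-6-methoxyphenyl]-4-oxo-4H-pyran-2-yl}-2,3,4-trimethoxycyclobut-2-en-1-one | COC1=C(OC)C(OC)(c2cc(=O)cc(-c3c(OC)cccc3OCc3ccccc3)o2)C1=O | intermediate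
11 | (3Z)-4-{6-[2-(benzyloxy)-6-methoxyphenyl]-4-oxo-4H-pyran-2-yl}-2,3,4-trimethoxybuta-1,3-dien-1-one (vinylketene) | O=C=C(OC)/C(OC)=C(/OC)c1cc(=O)cc(-c2c(OC)cccc2OCc2ccccc2)o1 | intermediate
12 | racemic 2-[2-(benzyloxy)-6-methoxyphenyl]-6,7,8-trimethoxy-4aH-chromene-4,5-dione | COC1=C(OC)C(=O)C2C(=O)C=C(-c3c(OC)cccc3OCc3ccccc3)OC2=C1OC | intermediate
13 | 2'-(benzyloxy)-5-hydroxy-6,7,8,6'-tetramethoxyflavone | COc1cccc(OCc2ccccc2)c1-c1cc(=O)c2c(O)c(OC)c(OC)c(OC)c2o1 | intermediate
14 | 5,2'-dihydroxy-6,7,8,6'-tetramethoxyflavone | COc1cccc(O)c1-c1cc(=O)c2c(O)c(OC)c(OC)c(OC)c2o1 | intermediate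
15 | 5,6,2'-trihydroxy-7,8,6'-trimethoxyflavone | COc1cccc(O)c1-c1cc(=O)c2c(O)c(O)c(OC)c(OC)c2o1 | target

## Step count

Total steps: 8. Longest linear sequence: 8 steps (1 → 15).

## Steps most likely to fail

**Step 6 (key step).** The vinylketene may be consumed by dimerisation, or by acylating the product phenol, faster than it closes onto the electron-poor pyranone double bond. The fallback is a chalcone-based flavone synthesis that sets out from benzyl bromide 2 and comes back at 14.
- Benzyl bromide 2 would alkylate purchased 2-hydroxy-6-methoxybenzaldehyde F1 (K2CO3, DMF) to give 2-(benzyloxy)-6-methoxybenzaldehyde F2.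
- Claisen–Schmidt condensation of F2 with purchased 2'-hydroxy-3',4',5',6'-tetramethoxyacetophenone F3 (KOH, EtOH, rt) should give (E)-3-[2-(benzyloxy)-6-methoxyphenyl]-1-(2-hydroxy-3,4,5,6-tetramethoxyphenyl)prop-2-en-1-one F4.
- Oxidative cyclisation with catalytic I2 in DMSO at 130 °C should give 2'-(benzyloxy)-5,6,7,8,6'-pentamethoxyflavone F5.
- BCl3 in CH2Cl2 (−78 → 0 °C) should then cleave the methyl ether peri to the carbonyl group and the benzyl ether, giving 14 ahead of step 8.

**Step 4.** Deprotonation may take place beside the carbonyl group instead of beside the ring oxygen, or the magnesiated pyranone may add to pyranone not yet metalated during the slow deprotonation. The fallback separates C–H activation from nucleophile generation; it sets out from 6 and comes back at 9.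
- 6 would be zincated with TMPZnCl·LiCl (THF, 25 °C) to {6-[2-(benzyloxy)-6-methoxyphenyl]-4-oxo-4H-pyran-2-yl}zinc chloride F6, a species that does not add to the pyranone.
- Iodolysis of F6 would give 2-[2-(benzyloxy)-6-methoxyphenyl]-6-iodo-4H-pyran-4-one F7, whose iodine position can be established before any squarate is committed.
- Iodine–magnesium exchange with iPrMgCl·LiCl in THF at −78 °C should then give 8 rapidly in the absence of free 6, and addition of 7 returns to 9.

**Step 8.** Site selectivity of the ether cleavage may be lost, with the crowded C7 or C8 methyl ether removed together with, or in place of, the C6 ether. The fallback uses squarate ester groups that are cleaved without touching methyl ethers; it sets out from 6 and comes back at 15.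
- Organomagnesium 8, made from 6 as in step 4, would be added to purchased diisopropyl squarate F8 to give racemic 4-{6-[2-(benzyloxy)-6-methoxyphenyl]-4-oxo-4H-pyran-2-yl}-4-hydroxy-2,3-di(propan-2-yloxy)cyclobut-2-en-1-one F9.
- Methylation (MeI, Ag2O) would give racemic 4-{6-[2-(benzyloxy)-6-methoxyphenyl]-4-oxo-4H-pyran-2-yl}-4-methoxy-2,3-di(propan-2-yloxy)cyclobut-2-en-1-one F10.
- Heating as in step 6, by way of 2,3-diisopropoxy vinylketene F11 and 6,7-diisopropoxy cyclohexadienone F12, should give 2'-(benzyloxy)-5-hydroxy-8,6'-dimethoxy-6,7-di(propan-2-yloxy)flavone F13.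
- BCl3 (CH2Cl2, −78 → 0 °C) should cleave the two secondary alkyl ethers and the benzyl ether but not the methyl ethers at C8 and C6', giving 5,6,7,2'-tetrahydroxy-8,6'-dimethoxyflavone F14.
- One equivalent of MeI with KHCO3 in DMF should then methylate the most acidic hydroxyl, the one at C7 para to the carbonyl group, to give 15.

## Further compounds

F1 | step 6 | 2-hydroxy-6-methoxybenzaldehyde | COc1cccc(O)c1C=O
F2 | step 6 | 2-(benzyloxy)-6-methoxybenzaldehyde | COc1cccc(OCc2ccccc2)c1C=O
F3 | step 6 | 2'-hydroxy-3',4',5',6'-tetramethoxyacetophenone | CC(=O)c1c(O)c(OC)c(OC)c(OC)c1OC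
F4 | step 6 | (E)-3-[2-(benzyloxy)-6-methoxyphenyl]-1-(2-hydroxy-3,4,5,6-tetramethoxyphenyl)prop-2-en-1-one | COc1cccc(OCc2ccccc2)c1/C=C/C(=O)c1c(O)c(OC)c(OC)c(OC)c1OC
F5 | step 6 | 2'-(benzyloxy)-5,6,7,8,6'-pentamethoxyflavone | COc1cccc(OCc2ccccc2)c1-c1cc(=O)c2c(OC)c(OC)c(OC)c(OC)c2o1
F6 | step 4 | {6-[2-(benzyloxy)-6-methoxyphenyl]-4-oxo-4H-pyran-2-yl}zinc chloride | COc1cccc(OCc2ccccc2)c1-c1cc(=O)cc([Zn]Cl)o1
F7 | step 4 | 2-[2-(benzyloxy)-6-methoxyphenyl]-6-iodo-4H-pyran-4-one | COc1cccc(OCc2ccccc2)c1-c1cc(=O)cc(I)o1
F8 | step 8 | diisopropyl squarate (3,4-di(propan-2-yloxy)cyclobut-3-ene-1,2-dione) | CC(C)OC1=C(OC(C)C)C(=O)C1=O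
F9 | step 8 | racemic 4-{6-[2-(benzyloxy)-6-methoxyphenyl]-4-oxo-4H-pyran-2-yl}-4-hydroxy-2,3-di(propan-2-yloxy)cyclobut-2-en-1-one | CC(C)OC1=C(OC(C)C)C(O)(c2cc(=O)cc(-c3c(OC)cccc3OCc3ccccc3)o2)C1=O
F10 | step 8 | racemic 4-{6-[2-(benzyloxy)-6-methoxyphenyl]-4-oxo-4H-pyran-2-yl}-4-methoxy-2,3-di(propan-2-yloxy)cyclobut-2-en-1-one | CC(C)OC1=C(OC(C)C)C(OC)(c2cc(=O)cc(-c3c(OC)cccc3OCc3ccccc3)o2)C1=O
F11 | step 8 | 2,3-diisopropoxy vinylketene, (3Z)-4-{6-[2-(benzyloxy)-6-methoxyphenyl]-4-oxo-4H-pyran-2-yl}-4-methoxy-2,3-di(propan-2-yloxy)buta-1,3-dien-1-one | O=C=C(OC(C)C)/C(OC(C)C)=C(/OC)c1cc(=O)cc(-c2c(OC)cccc2OCc2ccccc2)o1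
F12 | step 8 | 6,7-diisopropoxy cyclohexadienone, racemic 2-[2-(benzyloxy)-6-methoxyphenyl]-8-methoxy-6,7-di(propan-2-yloxy)-4aH-chromene-4,5-dione | CC(C)OC1=C(OC(C)C)C(=O)C2C(=O)C=C(-c3c(OC)cccc3OCc3ccccc3)OC2=C1OC
F13 | step 8 | 2'-(benzyloxy)-5-hydroxy-8,6'-dimethoxy-6,7-di(propan-2-yloxy)flavone | COc1cccc(OCc2ccccc2)c1-c1cc(=O)c2c(O)c(OC(C)C)c(OC(C)C)c(OC)c2o1
F14 | step 8 | 5,6,7,2'-tetrahydroxy-8,6'-dimethoxyflavone | COc1cccc(O)c1-c1cc(=O)c2c(O)c(O)c(O)c(OC)c2o1
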